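The route rests on opening the 2,5-dihydrofuran at its O–C2 and C15–C16 bonds (cembrane numbering: C2 the ring methine beside C3=C4, C15 the ring alkene carbon bearing CH2OAc, C16 the ring OCH2). The key step exploits that the ring O–CH2 unit spans C2 and C15 across C1: hung on the C2 oxygen of an enantioenriched enynyl carbinol as a tributylstannylmethyl ether, it is moved by a [2,3]-Wittig–Still shift onto alkyne carbon C15 (centre to allene axis), and iodoetherification returns the oxygen to C2 (axis to centre). The C1 iodide left behind then closes the 14-membered carbocycle by B-alkyl Suzuki coupling.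

Key step: step 9

Numbering used in the names: cembrane numbering of the target (C1=C15 ring alkene, C2 the O-bearing methine, C3=C4, C7/C8 epoxide, C11=C12, C13 and C14 the CH2 groups leading back to C1, C16 the ring OCH2, C17 the CH2OAc carbon). The target is (2R,7R,8R).

Assumption: (S,S)-ProPhenol is taken as the ligand antipode that gives the (2R)-carbinol in step 7; if the facial sense is the opposite, (R,R)-ProPhenol is used and nothing else changes.

Step 1
Reactants: 1 (2E,6E)-farnesyl acetate
Product: 2 (2E,6E,10E)-12-hydroxyfarnesyl acetate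
Conditions: SeO2 (cat.), t-BuOOH, salicylic acid (cat.), CH2Cl2, rt
Reagents that add atoms: tert-butyl hydroperoxide CC(C)(C)OO; selenium dioxide O=[Se]=O
Why: The catalytic SeO2/t-BuOOH allylic oxidation (ene reaction, then [2,3]-shift) should take the terminal isopropylidene at its (E)-methyl group, the two inner trisubstituted alkenes being less reactive, and so give the (10E)-allylic alcohol.

Step 2
Reactants: 2 (2E,6E,10E)-12-hydroxyfarnesyl acetate
Product: 3 12-pivaloyloxyfarnesyl acetate
Conditions: PivCl, pyridine, DMAP (cat.), CH2Cl2, 0 °C to rt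
Reagents that add atoms: pivaloyl chloride CC(C)(C)C(Cl)=O
Why: Acylation of the primary allylic alcohol gives an ester that survives the later methanolysis of the acetate and makes the C11=C12 alkene electron-poor.

Step 3
Reactants: 3 12-pivaloyloxyfarnesyl acetate
Product: 4 (7R,8R)-epoxy diester
Conditions: D-fructose-derived Shi ketone (0.3 equiv), Oxone, K2CO3, Bu4NHSO4, MeCN/CH2(OMe)2/aq. Na2B4O7 buffer, 0 °C
Reagents that add atoms: Oxone, potassium peroxymonosulfate [K+].[O-]S(=O)(=O)OO
Why: In the Shi asymmetric epoxidation the two alkenes that carry an allylic acyloxy group are deactivated toward the chiral dioxirane, so only the central (E)-trisubstituted alkene should react, and the spiro transition state of the D-fructose-derived ketone should set both epoxide carbons as R.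

Step 4
Reactants: 4 (7R,8R)-epoxy diester
Product: 5 epoxy pivalate C2 allylic alcohol
Conditions: K2CO3, MeOH, 0 °C
Reagents that add atoms: none
Why: Transesterification removes the unhindered acetate much faster than the pivalate, and the epoxide is inert to methoxide at 0 °C.

Step 5
Reactants: 5 epoxy pivalate C2 allylic alcohol
Product: 6 (3E)-epoxy pivalate C2 enal
Conditions: MnO2, CH2Cl2, rt
Reagents that add atoms: none
Why: MnO2 oxidises only the allylic alcohol and should keep the (E) geometry of the C3=C4 bond.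

Step 6
Reactants: 7 propargyl alcohol
Product: 8 TBDPS propargyl ether
Conditions: TBDPSCl, imidazole, DMF, rt
Reagents that add atoms: tert-butyl(chloro)diphenylsilane CC(C)(C)[Si](Cl)(c1ccccc1)c2ccccc2
Why: Standard silylation; the bulky TBDPS group is chosen because it should not migrate between oxygen atoms in step 9.

Step 7
Reactants: 6 (3E)-epoxy pivalate C2 enal; 8 TBDPS propargyl ether
Product: 10 (2R)-enynyl carbinol, via methylzinc acetylide 9 (not isolated)
Conditions: (S,S)-ProPhenol (0.2 equiv), Me2Zn, Ph3PO (0.4 equiv), toluene, 0 °C to rt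
Reagents that add atoms: none
Why: In the Trost zinc–ProPhenol asymmetric alkynylation the dinuclear zinc catalyst binds aldehyde and alkynylzinc together and should deliver the alkyne to one face of the enal carbonyl, which sets C2 as R under catalyst control (the remote epoxide has no influence).

Step 8
Reactants: 10 (2R)-enynyl carbinol
Product: 11 (2R)-tributylstannylmethyl ether
Conditions: KH, Bu3SnCH2I, THF, 0 °C to rt
Reagents that add atoms: (iodomethyl)tributylstannane CCCC[Sn](CCCC)(CCCC)CI
Why: Williamson etherification of the potassium alkoxide (Still's preparation of stannylmethyl ethers) alkylates oxygen only, so C2 is untouched.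

Step 9
Reactants: 11 (2R)-tributylstannylmethyl ether
Product: 14 (2R)-C1-iodo-2,5-dihydrofuran pivalate, via α-alkoxymethyllithium 12 (not isolated), via lithium allenylmethoxide 13 (not isolated)
Conditions: n-BuLi (1.1 equiv), THF, −78 °C, 30 min; then NIS, THF, −78 to −20 °C
Reagents that add atoms: N-iodosuccinimide O=C1CCC(=O)N1I
Why: Tin–lithium exchange gives the α-alkoxymethyllithium 12, whose [2,3]-sigmatropic Wittig–Still shift across the propargylic C2–C1≡C15 unit forms C15–C16 and releases the oxygen from C2, giving the allenylmethoxide 13 with the C2 centre transferred suprafacially to the allene axis; NIS then activates the C1=C2 bond of the allene and the alkoxide adds to C2 anti to iodine, which re-forms O–C2 and leaves iodine on C1. The closest known reactions are the Wittig–Still rearrangement of propargylic stannylmethyl ethers to allenylmethanols and the halocyclisation of α-allenols to 3-halo-2,5-dihydrofurans, here run in one flask. The dihydrofuran closes in the 5-endo mode onto the activated allene terminus. C2 is the only new stereocentre: C16 is delivered to the face of C15 from which the oxygen left C2, and the oxygen returns to C2 from that same face, so the (2R) configuration of 11 should be retained overall. The step needs the shift to run across the alkyne and not across the C3=C4 allyl unit or as a [1,2]-shift, which the unhindered alkyne terminus (against the fully substituted C4) and the low temperature should secure, and it needs the two CH2O arms on C15 to stay different, which the non-migrating TBDPS group secures.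

Step 10
Reactants: 14 (2R)-C1-iodo-2,5-dihydrofuran pivalate
Product: 15 C13 allylic alcohol
Conditions: i-Bu2AlH, CH2Cl2, −78 °C
Reagents that add atoms: none
Why: Reductive cleavage of the pivalate at −78 °C should leave the trisubstituted epoxide, the alkenyl iodide and the silyl ether untouched.

Step 11
Reactants: 15 C13 allylic alcohol
Product: 16 (11E)-C13 enal
Conditions: MnO2, CH2Cl2, rt
Reagents that add atoms: none
Why: Chemoselective oxidation of the only free (allylic) alcohol, with retention of the C11=C12 geometry.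

Step 12
Reactants: 16 (11E)-C13 enal
Product: 17 C11=C12–C13=C14 diene
Conditions: Ph3PCH3Br, KHMDS, THF, −78 to 0 °C
Reagents that add atoms: methyltriphenylphosphonium bromide C[P+](c1ccccc1)(c2ccccc2)c3ccccc3.[Br-]
Why: Wittig methylenation of the enal adds C14 as a terminal vinyl carbon; the alkenyl iodide and the epoxide do not react with the ylide.

Step 13
Reactants: 17 C11=C12–C13=C14 diene
Product: 19 macrocyclic TBDPS ether, via B-alkyl-9-BBN borane 18 (not isolated)
Conditions: 9-BBN-H, THF, 0 °C to rt; then slow addition to Pd(dppf)Cl2 (0.2 equiv), AsPh3, Cs2CO3, DMF/THF/H2O, 50 °C, 0.002 M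
Reagents that add atoms: none
Why: 9-BBN should add only to the terminal vinyl group of the diene (boron on C14), and intramolecular B-alkyl Suzuki–Miyaura coupling with the C1 iodide under high dilution should form the C1–C14 bond and the 14-membered ring without touching any stereocentre or alkene geometry.

Step 14
Reactants: 19 macrocyclic TBDPS ether
Product: 20 deacetyl lobophynin B
Conditions: Bu4NF, THF, 0 °C to rt
Reagents that add atoms: none
Why: Fluoride cleaves the silyl ether under conditions that leave the epoxide and the dihydrofuran intact.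

Step 15
Reactants: 20 deacetyl lobophynin B
Product: 21 lobophynin B
Conditions: Ac2O, pyridine, DMAP (cat.), CH2Cl2, 0 °C
Reagents that add atoms: acetic anhydride CC(=O)OC(C)=O
Why: Acetylation of the single primary allylic alcohol under basic conditions, which the acid-sensitive epoxide tolerates.

Compound list
1 | (2E,6E)-farnesyl acetate | CC(C)=CCC/C(C)=C/CC/C(C)=C/COC(C)=O | starting material
2 | (2E,6E,10E)-12-hydroxy-3,7,11-trimethyldodeca-2,6,10-trien-1-yl acetate | OC/C(C)=C/CC/C(C)=C/CC/C(C)=C/COC(C)=O | intermediate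
3 | (2E,6E,10E)-12-acetoxy-2,6,10-trimethyldodeca-2,6,10-trien-1-yl pivalate | CC(C)(C)C(=O)OC/C(C)=C/CC/C(C)=C/CC/C(C)=C/COC(C)=O | intermediate
4 | (6R,7R)-6,7-epoxide of 3 (trans epoxide of the central alkene; C7 and C8 of the target, both R) | CC(C)(C)C(=O)OC/C(C)=C/CC[C@@]1(C)O[C@@H]1CC/C(C)=C/COC(C)=O | intermediate
5 | epoxy pivalate with free C2 allylic alcohol, (7R,8R), 3E, 11E | CC(C)(C)C(=O)OC/C(C)=C/CC[C@@]1(C)O[C@@H]1CC/C(C)=C/CO | intermediate
6 | epoxy pivalate C2 enal, (7R,8R), 3E, 11E | CC(C)(C)C(=O)OC/C(C)=C/CC[C@@]1(C)O[C@@H]1CC/C(C)=C/C=O | intermediate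
7 | propargyl alcohol | C#CCO | starting material
8 | tert-butyl(diphenyl)(prop-2-yn-1-yloxy)silane | C#CCO[Si](c1ccccc1)(c2ccccc2)C(C)(C)C | intermediate
9 | methylzinc acetylide of 8 | C[Zn]C#CCO[Si](c1ccccc1)(c2ccccc2)C(C)(C)C | intermediate
10 | (2R)-enynyl carbinol: C2–OH flanked by (E)-C3=C4 and the C1≡C15 alkyne bearing C17H2OTBDPS; (7R,8R)-epoxide; C13 pivalate | CC(C)(C)C(=O)OC/C(C)=C/CC[C@@]1(C)O[C@@H]1CC/C(C)=C/[C@@H](O)C#CCO[Si](c2ccccc2)(c3ccccc3)C(C)(C)C | intermediate
11 | (2R)-tributylstannylmethyl ether of 10 | CC(C)(C)C(=O)OC/C(C)=C/CC[C@@]1(C)O[C@@H]1CC/C(C)=C/[C@@H](OC[Sn](CCCC)(CCCC)CCCC)C#CCO[Si](c2ccccc2)(c3ccccc3)C(C)(C)C | intermediate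
12 | (2R)-α-alkoxymethyllithium from 11 | CC(C)(C)C(=O)OC/C(C)=C/CC[C@@]1(C)O[C@@H]1CC/C(C)=C/[C@@H](OC[Li])C#CCO[Si](c2ccccc2)(c3ccccc3)C(C)(C)C | intermediate
13 | lithium allenylmethoxide, C2=C1=C15 allene of (aS) axis, C15 bearing C16H2OLi and C17H2OTBDPS | CC(C)(C)C(=O)OC/C(C)=C/CC[C@@]1(C)O[C@@H]1CC/C(C)=C/C([H])=[C@@]=C(CO[Li])CO[Si](c2ccccc2)(c3ccccc3)C(C)(C)C | intermediate
14 | (2R)-2,5-dihydrofuran with iodine on C1, CH2OTBDPS on C15 and the (7R,8R)-epoxy C3–C13 chain (C13 pivalate) on C2 | CC(C)(C)C(=O)OC/C(C)=C/CC[C@@]1(C)O[C@@H]1CC/C(C)=C/[C@H]2OCC(CO[Si](c3ccccc3)(c4ccccc4)C(C)(C)C)=C2I | intermediate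
15 | C13 allylic alcohol from 14 | OC/C(C)=C/CC[C@@]1(C)O[C@@H]1CC/C(C)=C/[C@H]2OCC(CO[Si](c3ccccc3)(c4ccccc4)C(C)(C)C)=C2I | intermediate
16 | (11E)-C13 enal | O=C/C(C)=C/CC[C@@]1(C)O[C@@H]1CC/C(C)=C/[C@H]2OCC(CO[Si](c3ccccc3)(c4ccccc4)C(C)(C)C)=C2I | intermediate
17 | (11E)-C11=C12–C13=C14 diene | C=C/C(C)=C/CC[C@@]1(C)O[C@@H]1CC/C(C)=C/[C@H]2OCC(CO[Si](c3ccccc3)(c4ccccc4)C(C)(C)C)=C2I | intermediate
18 | B-(C14-alkyl)-9-borabicyclo[3.3.1]nonane from 17 | C(C/C(C)=C/CC[C@@]1(C)O[C@@H]1CC/C(C)=C/[C@H]2OCC(CO[Si](c3ccccc3)(c4ccccc4)C(C)(C)C)=C2I)B5C6CCCC5CCC6 | intermediate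
19 | macrocyclic TBDPS ether (17-O-TBDPS deacetyl lobophynin B), (2R,7R,8R) | CC(C)(C)[Si](c4ccccc4)(c5ccccc5)OCC1=C2CC/C(C)=C/CC[C@@]3(C)O[C@@H]3CC/C(C)=C/[C@H]2OC1 | intermediate
20 | deacetyl lobophynin B (C17 alcohol), (2R,7R,8R) | OCC1=C2CC/C(C)=C/CC[C@@]3(C)O[C@@H]3CC/C(C)=C/[C@H]2OC1 | intermediate
21 | lobophynin B, (2R,7R,8R) | CC(=O)OCC1=C2CC/C(C)=C/CC[C@@]3(C)O[C@@H]3CC/C(C)=C/[C@H]2OC1 | target

Total step count: 15. Longest linear sequence: 14 steps (steps 1–5 and 7–15, from 1).

Steps most likely to fail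

Step 9. The α-alkoxy carbanion may shift across the C3=C4 allyl unit or by a [1,2]-path instead of across the alkyne. Chirality transfer may also erode through allyl-cation character at C2 during iodination, and NIS may attack other alkenes. The fallback builds the same allene by copper chemistry and sets out from 6. Alkynylation with 8 under the antipodal (R,R)-ProPhenol gives the (2S)-carbinol F1, and MsCl/Et3N (CH2Cl2, −20 °C) gives its mesylate F2, used crude. Anti-SN2′ displacement with the cuprate from (isopropoxydimethylsilyl)methylmagnesium chloride and CuBr·SMe2 (THF, −78 °C) gives the allenylmethylsilane F3, whose allene axis has the same sense as that of 13. Tamao oxidation (H2O2, KF, KHCO3, THF/MeOH) gives the allenylmethanol F4, and NIS (CH2Cl2, 0 °C) closes it to 14, where the route is rejoined.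

Step 13. Oxidative addition at the hindered tetrasubstituted iodoalkene may be slow, so that oligomerisation and protodeboronation outrun ring closure. The fallback closes the ring at C13–C14 by sulfone alkylation and sets out from 15. MsCl/Et3N then LiBr (THF) gives the allylic bromide F5, and PhSO2Na (DMF) gives the C13 phenyl sulfone F6. Stille hydroxymethylation of the iodide (Bu3SnCH2OH, Pd(PPh3)4, dioxane, 90 °C) gives the C14 alcohol F7, and MsCl/LiCl/2,4,6-collidine (DMF) gives the C14 chloride F8. KHMDS (THF, −78 °C, high dilution) gives the macrocyclic sulfone F9, and Na(Hg)/Na2HPO4 (MeOH, −20 °C) removes the sulfonyl group to give 19.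

Step 7. Addition to the β,β-disubstituted enal may be slow or of low (or opposite) facial selectivity. The fallback sets C2 by reduction and sets out from 6. The lithium acetylide of 8 (n-BuLi, THF, −78 °C) gives the C2 carbinol epimer mixture F10, and MnO2 (CH2Cl2) gives the ynone F11. Reduction with (R)-2-methyl-CBS-oxazaborolidine and catecholborane (toluene, −78 °C), in which the alkenyl group acts as the large and the alkynyl group as the small substituent, should give the (2R)-carbinol 10.

Further compounds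
F1 | step 9 | (2S)-epimer of 10 | CC(C)(C)C(=O)OC/C(C)=C/CC[C@@]1(C)O[C@@H]1CC/C(C)=C/[C@H](O)C#CCO[Si](c2ccccc2)(c3ccccc3)C(C)(C)C
F2 | step 9 | (2S)-mesylate of F1 | CC(C)(C)C(=O)OC/C(C)=C/CC[C@@]1(C)O[C@@H]1CC/C(C)=C/[C@H](OS(C)(=O)=O)C#CCO[Si](c2ccccc2)(c3ccccc3)C(C)(C)C
F3 | step 9 | allenylmethyl(isopropoxy)dimethylsilane, allene axis as in 13 | CC(C)(C)C(=O)OC/C(C)=C/CC[C@@]1(C)O[C@@H]1CC/C(C)=C/C([H])=[C@@]=C(C[Si](C)(C)OC(C)C)CO[Si](c2ccccc2)(c3ccccc3)C(C)(C)C
F4 | step 9 | (aS)-allenylmethanol (protonated form of 13) | CC(C)(C)C(=O)OC/C(C)=C/CC[C@@]1(C)O[C@@H]1CC/C(C)=C/C([H])=[C@@]=C(CO)CO[Si](c2ccccc2)(c3ccccc3)C(C)(C)C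
F5 | step 13 | C13 allylic bromide from 15 | BrC/C(C)=C/CC[C@@]1(C)O[C@@H]1CC/C(C)=C/[C@H]2OCC(CO[Si](c3ccccc3)(c4ccccc4)C(C)(C)C)=C2I
F6 | step 13 | C13 phenyl sulfone | O=S(=O)(c5ccccc5)C/C(C)=C/CC[C@@]1(C)O[C@@H]1CC/C(C)=C/[C@H]2OCC(CO[Si](c3ccccc3)(c4ccccc4)C(C)(C)C)=C2I
F7 | step 13 | C13 sulfone with C14 hydroxymethyl on C1 | O=S(=O)(c5ccccc5)C/C(C)=C/CC[C@@]1(C)O[C@@H]1CC/C(C)=C/[C@H]2OCC(CO[Si](c3ccccc3)(c4ccccc4)C(C)(C)C)=C2CO
F8 | step 13 | C13 sulfone with C14 chloromethyl on C1 | O=S(=O)(c5ccccc5)C/C(C)=C/CC[C@@]1(C)O[C@@H]1CC/C(C)=C/[C@H]2OCC(CO[Si](c3ccccc3)(c4ccccc4)C(C)(C)C)=C2CCl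
F9 | step 13 | macrocyclic C13 phenyl sulfone (C13 epimers) | CC(C)(C)[Si](c4ccccc4)(c5ccccc5)OCC1=C2CC(S(=O)(=O)c6ccccc6)/C(C)=C/CC[C@@]3(C)O[C@@H]3CC/C(C)=C/[C@H]2OC1
F10 | step 7 | C2 epimer mixture of the enynyl carbinol | CC(C)(C)C(=O)OC/C(C)=C/CC[C@@]1(C)O[C@@H]1CC/C(C)=C/C(O)C#CCO[Si](c2ccccc2)(c3ccccc3)C(C)(C)C
F11 | step 7 | C2 ynone | CC(C)(C)C(=O)OC/C(C)=C/CC[C@@]1(C)O[C@@H]1CC/C(C)=C/C(=O)C#CCO[Si](c2ccccc2)(c3ccccc3)C(C)(C)C
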